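The 2-aryl-3-(hydroxymethyl)-2,3-dihydrobenzofuran is traced back to a cyclopropane fused across the C2=C3 bond of a benzofuran. The feature exploited lies in the dihydrofuran ring: C3 bears one exocyclic carbon (CH2OH) and C2 an aryl group on the opposite face. A single asymmetric carbene transfer from ethyl diazoacetate to 7-(benzyloxy)-5-bromobenzofuran makes the lasting C3–CH bond and a sacrificial C2–CH bond, closes the three-membered ring and fixes the absolute configuration at C3. Its cis fusion later steers guaiacol onto C2 anti to that carbon. The C5 bromide becomes the flavonol, and the surplus ester carbon is removed by radical decarboxylation.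

Key step: step 5

Remark on the structures: the target is the (2R,3S)-trans isomer, and the exo cyclopropane of the key step is (1S,1aS,6bR), which maps onto it after inversion at C2; neither structure needs correction. The C3 descriptor reads R while the side chain is CH2CO2R and S once it is CH2OH, with no change in geometry.

Remark on the precursor: bromine and the benzyl ether are kept unchanged. Both are inert to copper carbenes; bromine, para to the ring oxygen, damps ionisation at C2 in step 6 and allows the absolute configuration to be checked by anomalous dispersion; benzyl makes the final deprotection one hydrogenolysis.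

Assumption: the (S,S) antipode of t-Bu-BOX is taken to give the required enantiomer; the sense of induction is to be confirmed on the first batch, and the equally available (R,R) ligand used if it is opposite.

Step 1
Reactants: 1 2,3-dihydroxybenzaldehyde
Product: 2 3-(benzyloxy)-2-hydroxybenzaldehyde
Conditions: NaH (2.2 equiv), DMSO, rt; BnBr (1.0 equiv), rt; aq HCl
Reagents that add atoms: benzyl bromide, BrCc1ccccc1
Why: Williamson etherification of the dianion, in which the 2-phenoxide is chelated and delocalised into the formyl group, so the 3-phenoxide is the more nucleophilic oxygen.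

Step 2
Reactants: 2 3-(benzyloxy)-2-hydroxybenzaldehyde
Product: 3 3-(benzyloxy)-5-bromo-2-hydroxybenzaldehyde
Conditions: NBS (1.05 equiv), MeCN, 0 °C to rt
Reagents that add atoms: N-bromosuccinimide, O=C1CCC(=O)N1Br
Why: Electrophilic aromatic bromination at C5, the position para to the free phenol and meta to the formyl group, as in the bromination of o-vanillin.

Step 3
Reactants: 3 3-(benzyloxy)-5-bromo-2-hydroxybenzaldehyde; 4 ethyl bromoacetate
Product: 6 [2-(benzyloxy)-4-bromo-6-formylphenoxy]acetic acid, via ethyl ester 5 (not isolated)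
Conditions: K2CO3, DMF, 50 °C; then 2 M aq NaOH, rt; aq HCl
Reagents that add atoms: sodium hydroxide, [Na+].[OH-]
Why: Williamson O-alkylation of the phenoxide with the α-halo ester, followed by saponification in the same flask.

Step 4
Reactants: 6 [2-(benzyloxy)-4-bromo-6-formylphenoxy]acetic acid
Product: 7 7-(benzyloxy)-5-bromo-1-benzofuran
Conditions: NaOAc, Ac2O, AcOH, reflux
Reagents that add atoms: none
Why: Rössing benzofuran synthesis, an intramolecular Perkin-type condensation of the aryloxyacetic acid onto the ortho aldehyde with decarboxylative dehydration, as used for benzofuran and 7-alkoxybenzofurans.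

Step 5
Reactants: 7 7-(benzyloxy)-5-bromo-1-benzofuran; 8 ethyl diazoacetate
Product: 9 ethyl (1S,1aS,6bR)-3-(benzyloxy)-5-bromo-1a,6b-dihydro-1H-cyclopropa[b][1]benzofuran-1-carboxylate (ester exo: anti to the ring oxygen and the arene)
Conditions: CuOTf·½C6H6 (5 mol %), (S,S)-t-Bu-BOX (6 mol %), 8 (3 equiv, syringe pump, 12 h), CH2Cl2, 0 °C to rt
Reagents that add atoms: none
Why: The Cu(I)–bis(oxazoline) complex decomposes the diazo ester with loss of N2 to an electrophilic copper carbene, which adds to the enol-ether-like furan C2=C3 bond in an asynchronous concerted step, with C3 bonding first. The closest known reaction type is the Cu–BOX-catalysed asymmetric cyclopropanation of furans, benzofurans and enol ethers with diazoacetates. The three-membered ring is closed by this suprafacial [2+1] carbene addition, which necessarily gives the cis ring fusion. C1a and C6b are set together by the ligand-controlled choice of the benzofuran enantioface, and C1 by the exo preference of the ester, which avoids the arene in the transition state. The step needs chemoselectivity for C2=C3 over the benzo ring, the benzyl ether and the C–Br bond; the polarised enol-ether π bond is the most nucleophilic site, bromine and the aryl benzyl ether are inert to copper carbenes, and slow addition of the diazo ester suppresses carbene dimerisation.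

Step 6
Reactants: 9 ethyl (1S,1aS,6bR)-3-(benzyloxy)-5-bromo-1a,6b-dihydro-1H-cyclopropa[b][1]benzofuran-1-carboxylate; 10 guaiacol (2-methoxyphenol)
Product: 11 ethyl 2-[(2R,3R)-7-(benzyloxy)-5-bromo-2-(4-hydroxy-3-methoxyphenyl)-2,3-dihydro-1-benzofuran-3-yl]acetate (2,3-trans)
Conditions: 10 (5 equiv), Sc(OTf)3 (10 mol %), CH2Cl2/HFIP 4:1, −20 to 0 °C
Reagents that add atoms: none
Why: Proposed new method: Lewis-acid activation of the ester polarises the C1a–C1 bond of this donor–acceptor cyclopropane (donor: the ring oxygen), and guaiacol attacks C2 through its position para to OH from the face opposite the departing carbon (inversion, or anti to the C3 chain if an oxocarbenium ion pair intervenes), which should give the 2,3-trans product with C3 untouched; the closest known reaction types are the stereoinvertive Friedel–Crafts opening of aryl-donor cyclopropane-1,1-diesters by electron-rich arenes and the Lewis-acid opening of 2-alkoxycyclopropanecarboxylates by O- and C-nucleophiles.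

Step 7
Reactants: 11 ethyl 2-[(2R,3R)-7-(benzyloxy)-5-bromo-2-(4-hydroxy-3-methoxyphenyl)-2,3-dihydro-1-benzofuran-3-yl]acetate
Product: 12 ethyl 2-[(2R,3R)-7-(benzyloxy)-2-[4-(benzyloxy)-3-methoxyphenyl]-5-bromo-2,3-dihydro-1-benzofuran-3-yl]acetate
Conditions: BnBr (1.2 equiv), K2CO3, DMF, rt
Reagents that add atoms: benzyl bromide, BrCc1ccccc1
Why: Williamson etherification of the only free phenol, which also blocks quinone-methide opening of the C2–O bond in the later basic steps.

Step 8
Reactants: 12 ethyl 2-[(2R,3R)-7-(benzyloxy)-2-[4-(benzyloxy)-3-methoxyphenyl]-5-bromo-2,3-dihydro-1-benzofuran-3-yl]acetate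
Product: 13 2-[(2R,3R)-7-(benzyloxy)-2-[4-(benzyloxy)-3-methoxyphenyl]-5-bromo-2,3-dihydro-1-benzofuran-3-yl]acetic acid
Conditions: LiOH·H2O, THF/MeOH/H2O, rt; aq HCl
Reagents that add atoms: lithium hydroxide, [Li+].[OH-]
Why: Ester saponification; the only enolisable position is the CH2 group, so neither stereocentre can epimerise.

Step 9
Reactants: 13 2-[(2R,3R)-7-(benzyloxy)-2-[4-(benzyloxy)-3-methoxyphenyl]-5-bromo-2,3-dihydro-1-benzofuran-3-yl]acetic acid
Product: 16 [(2R,3S)-7-(benzyloxy)-2-[4-(benzyloxy)-3-methoxyphenyl]-5-bromo-2,3-dihydro-1-benzofuran-3-yl]methanol, via Barton ester 14 (not isolated), via hydroperoxide 15 (not isolated)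
Conditions: N-hydroxypyridine-2-thione, DCC, DMAP (cat.), CH2Cl2, 0 °C, dark; then t-BuSH, O2, toluene, visible light, 0 °C to rt; then PPh3, rt
Reagents that add atoms: dioxygen, O=O
Why: Barton decarboxylation with oxygen trapping, in which the thiyl-radical chain fragments the thiohydroxamate ester to a primary alkyl radical that O2 captures faster than it can rearrange, and PPh3 reduces the hydroperoxide; C2 and C3 take no part.

Step 10
Reactants: 16 [(2R,3S)-7-(benzyloxy)-2-[4-(benzyloxy)-3-methoxyphenyl]-5-bromo-2,3-dihydro-1-benzofuran-3-yl]methanol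
Product: 18 (2R,3S)-7-(benzyloxy)-2-[4-(benzyloxy)-3-methoxyphenyl]-3-(hydroxymethyl)-2,3-dihydro-1-benzofuran-5-carbaldehyde, via dilithio intermediate 17 (not isolated)
Conditions: n-BuLi (2.2 equiv), THF, −78 °C; DMF (5 equiv), −78 to 0 °C; aq NH4Cl
Reagents that add atoms: N,N-dimethylformamide, CN(C)C=O
Why: Bromine–lithium exchange on the lithium alkoxide (the first equivalent of base only deprotonates the alcohol) followed by formylation with DMF, a Bouveault aldehyde synthesis.

Step 11
Reactants: 19 2,4,6-trihydroxyacetophenone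
Product: 20 1-[2,4-bis(benzyloxy)-6-hydroxyphenyl]ethan-1-one
Conditions: BnBr (2.1 equiv), K2CO3, DMF, rt
Reagents that add atoms: benzyl bromide, BrCc1ccccc1
Why: Williamson etherification that stops at the dibenzyl ether, because the last hydroxyl is locked in a hydrogen bond to the ketone.

Step 12
Reactants: 18 (2R,3S)-7-(benzyloxy)-2-[4-(benzyloxy)-3-methoxyphenyl]-3-(hydroxymethyl)-2,3-dihydro-1-benzofuran-5-carbaldehyde; 20 1-[2,4-bis(benzyloxy)-6-hydroxyphenyl]ethan-1-one
Product: 21 (2E)-1-[2,4-bis(benzyloxy)-6-hydroxyphenyl]-3-[(2R,3S)-7-(benzyloxy)-2-[4-(benzyloxy)-3-methoxyphenyl]-3-(hydroxymethyl)-2,3-dihydro-1-benzofuran-5-yl]prop-2-en-1-one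
Conditions: 50% aq KOH, EtOH/THF, rt
Reagents that add atoms: none
Why: Claisen–Schmidt condensation of a non-enolisable aryl aldehyde with the methyl ketone, the E-enone arising from E1cB dehydration.

Step 13
Reactants: 21 (2E)-1-[2,4-bis(benzyloxy)-6-hydroxyphenyl]-3-[(2R,3S)-7-(benzyloxy)-2-[4-(benzyloxy)-3-methoxyphenyl]-3-(hydroxymethyl)-2,3-dihydro-1-benzofuran-5-yl]prop-2-en-1-one
Product: 22 5,7-bis(benzyloxy)-2-[(2R,3S)-7-(benzyloxy)-2-[4-(benzyloxy)-3-methoxyphenyl]-3-(hydroxymethyl)-2,3-dihydro-1-benzofuran-5-yl]-3-hydroxy-4H-chromen-4-one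
Conditions: 30% aq H2O2, 2 M aq NaOH, MeOH/THF, 0 °C to rt
Reagents that add atoms: hydrogen peroxide, OO
Why: Algar–Flynn–Oyamada oxidative cyclisation of a 2'-hydroxychalcone with alkaline hydrogen peroxide, a standard entry to 5,7-dialkoxyflavonols that leaves the remote stereocentres alone.

Step 14
Reactants: 22 5,7-bis(benzyloxy)-2-[(2R,3S)-7-(benzyloxy)-2-[4-(benzyloxy)-3-methoxyphenyl]-3-(hydroxymethyl)-2,3-dihydro-1-benzofuran-5-yl]-3-hydroxy-4H-chromen-4-one
Product: 23 2,3-dehydrosilychristin, 3,5,7-trihydroxy-2-[(2R,3S)-7-hydroxy-2-(4-hydroxy-3-methoxyphenyl)-3-(hydroxymethyl)-2,3-dihydro-1-benzofuran-5-yl]-4H-chromen-4-one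
Conditions: H2 (1 atm), 10% Pd/C, THF/MeOH, rt, stopped at full debenzylation
Reagents that add atoms: none
Why: Catalytic hydrogenolysis of four aryl benzyl ethers; under neutral conditions at 1 atm the cyclic benzylic C2–O bond and the flavonol enone are expected to survive.

Compound list
1 | 2,3-dihydroxybenzaldehyde | O=Cc1cccc(O)c1O | starting material
2 | 3-(benzyloxy)-2-hydroxybenzaldehyde | O=Cc1cccc(OCc2ccccc2)c1O | intermediate
3 | 3-(benzyloxy)-5-bromo-2-hydroxybenzaldehyde | O=Cc1cc(Br)cc(OCc2ccccc2)c1O | intermediate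
4 | ethyl bromoacetate | CCOC(=O)CBr | starting material
5 | ethyl [2-(benzyloxy)-4-bromo-6-formylphenoxy]acetate (not isolated) | CCOC(=O)COc1c(C=O)cc(Br)cc1OCc1ccccc1 | intermediate
6 | [2-(benzyloxy)-4-bromo-6-formylphenoxy]acetic acid | OC(=O)COc1c(C=O)cc(Br)cc1OCc1ccccc1 | intermediate
7 | 7-(benzyloxy)-5-bromo-1-benzofuran | Brc1cc(OCc2ccccc2)c2occc2c1 | intermediate
8 | ethyl diazoacetate | CCOC(=O)C=[N+]=[N-] | starting material
9 | ethyl (1S,1aS,6bR)-3-(benzyloxy)-5-bromo-1a,6b-dihydro-1H-cyclopropa[b][1]benzofuran-1-carboxylate (exo ester) | CCOC(=O)[C@@H]1[C@H]2Oc3c(OCc4ccccc4)cc(Br)cc3[C@@H]12 | intermediate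
10 | guaiacol (2-methoxyphenol) | COc1ccccc1O | starting material
11 | ethyl 2-[(2R,3R)-7-(benzyloxy)-5-bromo-2-(4-hydroxy-3-methoxyphenyl)-2,3-dihydro-1-benzofuran-3-yl]acetate | COc1cc([C@@H]2Oc3c(OCc4ccccc4)cc(Br)cc3[C@H]2CC(=O)OCC)ccc1O | intermediate
12 | ethyl 2-[(2R,3R)-7-(benzyloxy)-2-[4-(benzyloxy)-3-methoxyphenyl]-5-bromo-2,3-dihydro-1-benzofuran-3-yl]acetate | COc1cc([C@@H]2Oc3c(OCc4ccccc4)cc(Br)cc3[C@H]2CC(=O)OCC)ccc1OCc1ccccc1 | intermediate
13 | 2-[(2R,3R)-7-(benzyloxy)-2-[4-(benzyloxy)-3-methoxyphenyl]-5-bromo-2,3-dihydro-1-benzofuran-3-yl]acetic acid | COc1cc([C@@H]2Oc3c(OCc4ccccc4)cc(Br)cc3[C@H]2CC(=O)O)ccc1OCc1ccccc1 | intermediate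
14 | 2-thioxopyridin-1(2H)-yl ester of acid 13 (Barton ester, not isolated) | COc1cc([C@@H]2Oc3c(OCc4ccccc4)cc(Br)cc3[C@H]2CC(=O)On2ccccc2=S)ccc1OCc1ccccc1 | intermediate
15 | (2R,3S)-7-(benzyloxy)-2-[4-(benzyloxy)-3-methoxyphenyl]-5-bromo-3-(hydroperoxymethyl)-2,3-dihydro-1-benzofuran (not isolated) | COc1cc([C@@H]2Oc3c(OCc4ccccc4)cc(Br)cc3[C@H]2COO)ccc1OCc1ccccc1 | intermediate
16 | [(2R,3S)-7-(benzyloxy)-2-[4-(benzyloxy)-3-methoxyphenyl]-5-bromo-2,3-dihydro-1-benzofuran-3-yl]methanol | COc1cc([C@@H]2Oc3c(OCc4ccccc4)cc(Br)cc3[C@H]2CO)ccc1OCc1ccccc1 | intermediate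
17 | lithium alkoxide of 16 with lithium in place of bromine at C5 (dilithio species, not isolated) | COc1cc([C@@H]2Oc3c(OCc4ccccc4)cc([Li])cc3[C@H]2CO[Li])ccc1OCc1ccccc1 | intermediate
18 | (2R,3S)-7-(benzyloxy)-2-[4-(benzyloxy)-3-methoxyphenyl]-3-(hydroxymethyl)-2,3-dihydro-1-benzofuran-5-carbaldehyde | COc1cc([C@@H]2Oc3c(OCc4ccccc4)cc(C=O)cc3[C@H]2CO)ccc1OCc1ccccc1 | intermediate
19 | 2,4,6-trihydroxyacetophenone | CC(=O)c1c(O)cc(O)cc1O | starting material
20 | 1-[2,4-bis(benzyloxy)-6-hydroxyphenyl]ethan-1-one | CC(=O)c1c(O)cc(OCc2ccccc2)cc1OCc1ccccc1 | intermediate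
21 | (2E)-1-[2,4-bis(benzyloxy)-6-hydroxyphenyl]-3-[(2R,3S)-7-(benzyloxy)-2-[4-(benzyloxy)-3-methoxyphenyl]-3-(hydroxymethyl)-2,3-dihydro-1-benzofuran-5-yl]prop-2-en-1-one | COc1cc([C@@H]2Oc3c(OCc4ccccc4)cc(/C=C/C(=O)c5c(O)cc(OCc6ccccc6)cc5OCc7ccccc7)cc3[C@H]2CO)ccc1OCc8ccccc8 | intermediate
22 | 5,7-bis(benzyloxy)-2-[(2R,3S)-7-(benzyloxy)-2-[4-(benzyloxy)-3-methoxyphenyl]-3-(hydroxymethyl)-2,3-dihydro-1-benzofuran-5-yl]-3-hydroxy-4H-chromen-4-one | COc1cc([C@@H]2Oc3c(OCc4ccccc4)cc(-c5oc6cc(OCc7ccccc7)cc(OCc7ccccc7)c6c(=O)c5O)cc3[C@H]2CO)ccc1OCc8ccccc8 | intermediate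
23 | 2,3-dehydrosilychristin | COc1cc([C@@H]2Oc3c(O)cc(-c4oc5cc(O)cc(O)c5c(=O)c4O)cc3[C@H]2CO)ccc1O | target

Total steps: 14. Longest linear sequence: 13 (steps 1–10 and 12–14; step 11 is a one-step side branch).

Steps most likely to fail

1. Step 6 (proposed new method). Ionisation at C2 may outpace capture by the arene, and the resulting cation can lose the C3 proton and aromatise, erasing the stereocentre. Guaiacol may also react through oxygen or through the wrong ring carbon. The fallback sets out from 9 and uses two known reactions. Acid-catalysed methanolysis (TsOH cat., MeOH, 0 °C), the standard acetal-forming opening of 2-oxycyclopropanecarboxylates, should give ethyl 2-[(2R,3R)-7-(benzyloxy)-5-bromo-2-methoxy-2,3-dihydro-1-benzofuran-3-yl]acetate F1; its C2 epimer would serve equally. Commercial 4-(benzyloxy)-3-methoxyphenylboronic acid is converted with KHF2 into potassium [4-(benzyloxy)-3-methoxyphenyl]trifluoroborate F2. BF3·OEt2-promoted coupling of the acetal with the aryltrifluoroborate (MeCN, 0 °C) transfers the aryl group by ipso substitution, anti to the C3 chain. This comes back to the route at 12, so step 7 is not needed.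

2. Step 5. The benzofuran C2=C3 bond may react too slowly with the copper carbene relative to carbene dimerisation, or enantioface discrimination may be insufficient. The fallback sets out from 7 and replaces asymmetric catalysis by resolution. Rh2(OAc)4-catalysed cyclopropanation with slowly added ethyl diazoacetate (CH2Cl2, rt) should give the racemic exo ester, rac-ethyl 3-(benzyloxy)-5-bromo-1a,6b-dihydro-1H-cyclopropa[b][1]benzofuran-1-carboxylate F3. Preparative chromatography on a chiral stationary phase separates the enantiomers, and the (1S,1aS,6bR) isomer is identified by anomalous-dispersion X-ray analysis. This comes back to the route at 9.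

3. Step 13. With an alkoxy group at C6' the phenoxide may close onto the α-carbon of the epoxidised enone, a five-membered closure that diverts material to an aurone. The fallback sets out from 21 and separates ring closure from hydroxylation. Iodine-catalysed oxidative cyclisation in DMSO (I2 10 mol %, 120 °C) should give the flavone 5,7-bis(benzyloxy)-2-[(2R,3S)-7-(benzyloxy)-2-[4-(benzyloxy)-3-methoxyphenyl]-3-(hydroxymethyl)-2,3-dihydro-1-benzofuran-5-yl]-4H-chromen-4-one F4. Epoxidation of its C2=C3 bond with dimethyldioxirane (acetone/CH2Cl2, 0 °C) and acid-catalysed opening (TsOH cat.) then installs the 3-hydroxyl. This comes back to the route at 22.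

Further compounds
F1 | step 6 | ethyl 2-[(2R,3R)-7-(benzyloxy)-5-bromo-2-methoxy-2,3-dihydro-1-benzofuran-3-yl]acetate | CO[C@@H]1Oc2c(OCc3ccccc3)cc(Br)cc2[C@H]1CC(=O)OCC
F2 | step 6 | potassium [4-(benzyloxy)-3-methoxyphenyl]trifluoroborate | [K+].COc1cc([B-](F)(F)F)ccc1OCc1ccccc1
F3 | step 5 | rac-ethyl exo-3-(benzyloxy)-5-bromo-1a,6b-dihydro-1H-cyclopropa[b][1]benzofuran-1-carboxylate (both enantiomers) | CCOC(=O)[C@@H]1[C@H]2Oc3c(OCc4ccccc4)cc(Br)cc3[C@@H]12.CCOC(=O)[C@H]1[C@@H]2Oc3c(OCc4ccccc4)cc(Br)cc3[C@H]12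
F4 | step 13 | 5,7-bis(benzyloxy)-2-[(2R,3S)-7-(benzyloxy)-2-[4-(benzyloxy)-3-methoxyphenyl]-3-(hydroxymethyl)-2,3-dihydro-1-benzofuran-5-yl]-4H-chromen-4-one | COc1cc([C@@H]2Oc3c(OCc4ccccc4)cc(-c5cc(=O)c6c(OCc7ccccc7)cc(OCc7ccccc7)cc6o5)cc3[C@H]2CO)ccc1OCc8ccccc8
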